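In a one-step world every percent of substrate lost turns up as product. The green run refutes that: by 6.00 h it has lost 96.9 % of its substrate and shows 19.2 % of product. The grey run has lost 98.1 % and shows 30.4 %.

| setting | green | grey | south | south-west | south-east | north-west |
|---|---|---|---|---|---|---|
| substrate | 0.016 M | 0.14 M | 0.20 M | 0.12 M | 0.059 M | 0.020 M |
| remark | run made earlier | run made earlier |  |  |  |  |
| time |  |  | 6.0 h | 6.0 h | 6.0 h | 6.0 h |

| run | time / h | product / % | substrate / % |
|---|---|---|---|
| green | 0.500 | 4.6 | 69.1 |
| green | 0.833 | 6.8 | 52.6 |
| green | 1.50 | 11.6 | 31.8 |
| green | 3.00 | 16.5 | 10.8 |
| green | 6.00 | 19.2 | 3.1 |
| grey | 1.33 | 21.3 | 29.1 |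
| grey | 2.50 | 27.1 | 10.2 |
| grey | 4.00 | 29.9 | 3.8 |
| grey | 5.00 | 30.9 | 2.9 |
| grey | 6.00 | 30.4 | 1.9 |

(scatter of a reading: 0.5 percentage points)

- the flasks by amount of product, in percent of the substrate charged, highest first, at 6.0 h (south / south-west / south-east / north-west)
- the amount of product, in percent of the substrate charged of the flask you put first, at 6.0 h
- the amount of product, in percent of the substrate charged of the flask you put last, at 6.0 h

- amounts and yields of product count crystals too
- given per volume of solution although it is solid: crystals
- reactions considered so far: substrate + product -> 2 product; substrate -> product; substrate <-> dormant form; crystals <-> product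

So I add a second step, the parking of substrate as dormant form. By balance that form holds 77.7 % in green and 67.7 % in grey, more than the product in each. With two first-order routes, the share of lost substrate found as product, the selectivity, does not depend on the charge. But grey ends 11 percentage points above green.

Next comes substrate + product -> 2 product, a route that speeds up with dissolved product. In green the share read is 0.149 at the first reading and 0.198 at the last, but a dormant form that returns slowly can raise it too, so this rise alone does not prove the route.

Last come the crystals, which take dissolved product away, so I expect that growth to flatten. From green to grey, a charge larger by a factor of 8.75 goes with product larger by a factor of 1.58.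

So I reckon in doublings. Between green and grey, product rises by 3.6 points per doubling of the charge. This gain per doubling is what I carry. It orders the flasks by charge. It gives south 32.2 %, which lies beyond the grey charge and is less sure, and north-west 20.4 %.

The forecast gives south > south-west > south-east > north-west, with 31 % for south and 21 % for north-west, holding that “Yield therefore saturates with concentration”. Its order is mine, but my south stands higher and my north-west lower.

    substrate + product → 2 product (k = 0.430 /M/min)
    substrate → product (k = 0.00180 /min)
    substrate ⇌ dormant form (K = 30.0, k = 0.0110 /min)
    crystals ⇌ product, rate k4*(cs4 - [product]) while solid is left; crystals form when [product] > cs4 (solubility = 3.60 mM, k = 0.0690 /min)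

The flasks stand south > south-west > south-east > north-west, from 35.6 % in south to 20.0 % in north-west. South's product moves by 5 points at charges of 0.143 M and 0.249 M, or at times of 1.84 h and 21.6 h. Read between south and north-west, the gain per doubling is 4.7 points, above the 3.6 points I carried. For a further flask charged with 0.080 M, the carried gain counted from grey gives 27.5 %, and the product in that flask stands at 26.0 %.

Readings and results were computed for substances that don't exist, noise included.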